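(The earlier runs and the new flask were generated by integration on assumed constants, noise included.)

Picture a one-step world: the charge changes the speed and never the mix. Maple's last reading shows more ring than alder's, though the two differ in both charge and temperature, so test that world on the runs.

| setting | maple | alder | north-west | east | west | south | north-east |
|---|---|---|---|---|---|---|---|
| starting material | 0.038 M | 0.47 M | 0.30 M | 0.060 M | 0.030 M | 0.10 M | 0.050 M |
| temperature | 75 °C | 90 °C | 90 °C | 90 °C | 90 °C | 90 °C | 90 °C |
| remark | run made earlier | run made earlier |  |  |  |  |  |
| time |  |  | 40 h | 40 h | 40 h | 40 h | 40 h |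

- maple (time / h: ring / %, open dimer / %, open trimer / %): 12.0: 10.7, 34.8, 3.0; 25.0: 12.8, 40.7, 4.8; 30.0: 16.4, 42.7, 5.7; 48.0: 19.4, 46.3, 8.2; 60.0: 22.1, 45.8, 10.4
- alder (time / h: ring / %, open dimer / %, open trimer / %): 2.50: 4.1, 63.3, 19.8; 8.00: 3.9, 61.1, 28.2; 12.0: 3.5, 58.7, 34.7; 20.0: 3.6, 56.4, 37.4; 30.0: 6.1, 53.4, 37.2

(scatter of a reading: 1 percentage point)

- all flasks from highest to lowest share of ring in all that became ring or open dimer or open trimer or over-reaction product, at 40 h (north-west / east / west / south / north-east)
- the share of ring in all that became ring or open dimer or open trimer or over-reaction product of the flask you put first, at 40 h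
- the share of ring in all that became ring or open dimer or open trimer or over-reaction product of the flask you put last, at 40 h

- in percentages every species weighs as the starting material in it: one open dimer counts as two
- in percentages every species weighs as the starting material in it: one open trimer counts as three

Let S be the starting material concentration and C its charge. Take S leaving by a second-order way to open dimer and a first-order way to ring, so −dS/dt = kS(a+S), with k the second-order constant, a the concentration at which both ways run equal, and a/(a+S) the instantaneous ring share. Alder's open dimer stays near 58.7% while ring goes from 4.1% at the first reading to 6.1% at the last, so don't feed ring from open dimer.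

Alder's last reading gives a ring share of 6.31% among the species read. Replace the curve by its mean: suppose S averages half of C, as in a straight fall, which gives a near 0.0158 M. In alder C far exceeds that, so distrust the mean and use the integral, share = a·ln[(a+C)/(a+E)]/(C−E), with E the S at the end. Iterated with E near nothing, it gives 8.66 mM, then a near 7.39 mM, the crossover concentration (a selectivity factor), a reading that carries the scatter.

Climb the time ladder. Reading alder's unaccounted material at 2.50 h as S gives k near 5.80 L mol⁻¹ h⁻¹. The dimer rung, the inverse of kC, takes 0.575 h in north-west and 5.75 h in west. Below a, S decays pseudo-first-order with τ, the inverse of ka, = 23.3 h, which is shorter than the 40 h allowed.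

So reckon west at E = 1.25 mM with share 37.7%, and north-west at 1.58 mM with 8.75%. The reckoned share is higher in west than in north-west, so rank the flasks by charge, lowest first.

The forecast, from “a dimer-stage intermediate that either closes (first order) or is captured by S”, says west > north-east > east > south > north-west, 40% and 10%, both shares above my figures.

The flasks give west > north-east > east > south > north-west, with 41.6% and 8.61%.

    2 starting material → open dimer (k = 4.36 L mol⁻¹ h⁻¹, Ea = 91.0 kJ mol⁻¹)
    starting material ⇌ dormant form (K = 0.980, k = 0.254 h⁻¹, Ea = 127 kJ mol⁻¹, ΔH = 20.0 kJ mol⁻¹)
    starting material → ring (k = 0.0768 h⁻¹, Ea = 115 kJ mol⁻¹)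
    ring → over-reaction product (k = 0.00624 h⁻¹, Ea = 120 kJ mol⁻¹)
    starting material + open dimer → open trimer (k = 1.14 L mol⁻¹ h⁻¹, Ea = 89.0 kJ mol⁻¹)
    (constants at 90 °C)

West, charged at 0.030 M against a = 7.39 mM, reckons 37.7% and stands at 41.6%. In north-west, starting material goes 23 times as fast into open dimer as into open trimer at 0.266 h, but that ratio is 0.086 at 40.0 h. That flask then holds open dimer 53.0%, open trimer 35.8% and ring 8.55%. The neighbour of north-west, charged at 0.12 M, reckons E = 1.51 mM and share 16.6%, and stands at 18.1%.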